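**Retrosynthetic overview**

1. Feature: in the seven-membered ring, the oxygen-bearing C8 is joined through the C9 methylene to the tetrasubstituted C1=C10 alkene at the fusion with the five-membered ring. C1–C10–C9 is therefore a latent 2-methylallyl cation, and C8 is a latent acyl anion, played here by a nitronate.
2. Endgame: O8 p-coumarate ⇐ trans-8,11-diol ⇐ reduction of the C8 ketone directed by the C11 hydroxyl ⇐ Nef reaction of the 8-nitroguai-1(10)-ene.
3. Key disconnection C8–C9: palladium-catalysed closure of a 1-isopropenylcyclopentyl methyl carbonate carrying the chain CH2–CH(CH2NO2)–CMe2OSi on C5. The five-membered ring is bought and the seven-membered ring is formed last.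
4. The nitro group enters last, by nitrite displacement of a C8 iodide. It comes after the isopropenylcerium addition to the cis-2,3-disubstituted cyclopentanone and after carbonate formation, because it would survive neither.
5. C4 and C5 come from a CBS carbinol at C1 that directs hydrogenation of the C4=C5 alkene. C5–C6 comes from a B-alkyl Suzuki coupling. C7 comes from the Sharpless epoxide of prenol, opened with inversion by a vinylcopper reagent.

Key step: step 15

**Remarks**

- Guaiane numbering is used for every intermediate: C1/C5 ring fusion, C15 methyl on C4, C11 carbinol carbon on C7, oxygen on C8, C14 methyl on C10.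
- TBS = tert-butyldimethylsilyl and TBSO = tert-butyldimethylsilyloxy.
- Assumption: the nitro compound from the key step is drawn as the C8 epimer with the nitro group trans to the C7 substituent. The other epimer would serve equally, because C8 becomes trigonal in the following step.

**Step 1**
Reactants: 1 3-methylbut-2-en-1-ol (prenol)
Product: 2 (R)-(3,3-dimethyloxiran-2-yl)methanol
Conditions: Ti(OiPr)4 (cat.), D-(−)-diisopropyl tartrate (cat.), t-BuOOH, 4 Å molecular sieves, CH2Cl2, −20 °C
Reagents that add atoms: tert-butyl hydroperoxide, CC(C)(C)OO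
Why: Sharpless asymmetric epoxidation of a primary allylic alcohol, in which the titanium complex of the D-(−)-tartrate delivers oxygen to the alkene face that makes the secondary epoxide carbon, the future C7, (R)-configured.

**Step 2**
Reactants: 2 (R)-(3,3-dimethyloxiran-2-yl)methanol; 3 vinylmagnesium bromide
Product: 4 (S)-2-ethenyl-3-methylbutane-1,3-diol
Conditions: 3 (excess), CuI (cat.), THF, −40 → −10 °C
Reagents that add atoms: none
Why: Copper-catalysed SN2 opening of a 2,3-epoxy alcohol goes to the secondary epoxide carbon because the other one is fully substituted, and it proceeds with inversion, so C7 takes up the vinyl carbon (future C6) anti to the oxygen that stays on C11, while any vicinal diol from the other regiochemistry can be removed by a periodate wash.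

**Step 3**
Reactants: 4 (S)-2-ethenyl-3-methylbutane-1,3-diol
Product: 5 (S)-1,3-bis(TBSO)-2-ethenyl-3-methylbutane
Conditions: TBSOTf, 2,6-lutidine, CH2Cl2, 0 °C → rt
Reagents that add atoms: tert-butyldimethylsilyl triflate, CC(C)(C)[Si](C)(C)OS(=O)(=O)C(F)(F)F
Why: Silylation with a silyl triflate and a hindered pyridine base covers the primary O8 and the tertiary O11 hydroxyl groups in one operation, and the bulky TBS group is chosen because it should not migrate between the two primary oxygens present after step 4, a shift that would invert C7.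

**Step 4**
Reactants: 5 (S)-1,3-bis(TBSO)-2-ethenyl-3-methylbutane
Product: 7 (S)-3-(TBSO)-2-[(TBSO)methyl]-3-methylbutan-1-ol, via aldehyde 6 (not isolated)
Conditions: O3, CH2Cl2/MeOH, −78 °C; then NaBH4, −78 → 0 °C
Reagents that add atoms: ozone, [O-][O+]=O
Why: Ozonolysis with borohydride work-up trims the vinyl group to the C6 hydroxymethyl group, and the aldehyde is reduced cold before its α-centre C7 can enolise.

**Step 5**
Reactants: 7 (S)-3-(TBSO)-2-[(TBSO)methyl]-3-methylbutan-1-ol
Product: 8 (S)-1,3-bis(TBSO)-2-(iodomethyl)-3-methylbutane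
Conditions: I2, PPh3, imidazole, CH2Cl2, 0 °C → rt
Reagents that add atoms: iodine, II
Why: Appel-type iodination converts the only free, primary hydroxyl group into the iodide by SN2 at C6 without touching C7.

**Step 6**
Reactants: 9 2-bromo-3-methylcyclopent-2-en-1-one
Product: 10 (S)-2-bromo-3-methylcyclopent-2-en-1-ol
Conditions: (R)-2-methyl-CBS-oxazaborolidine (cat.), BH3·SMe2, THF, −20 °C
Reagents that add atoms: none
Why: In this Corey–Bakshi–Shibata reduction the bromoalkene arm plays the large substituent and the CH2 arm the small one, so the (R)-oxazaborolidine should give the (S)-carbinol at C1, a temporary stereocentre that steers step 8.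

**Step 7**
Reactants: 8 (S)-1,3-bis(TBSO)-2-(iodomethyl)-3-methylbutane; 10 (S)-2-bromo-3-methylcyclopent-2-en-1-ol
Product: 13 (1S)-2-{(2S)-3-(TBSO)-2-[(TBSO)methyl]-3-methylbutyl}-3-methylcyclopent-2-en-1-ol, via alkyllithium 11 (not isolated), via lithium borate 12 (not isolated)
Conditions: 8, t-BuLi, Et2O, −78 °C; B-methoxy-9-BBN, THF, −78 °C → rt; then 10, Pd(dppf)Cl2 (cat.), aq. K3PO4, DMF, rt → 45 °C
Reagents that add atoms: none
Why: B-alkyl Suzuki–Miyaura coupling of a borate made by lithium–iodine exchange and trapping with B-methoxy-9-BBN, a protocol established for β-branched γ-silyloxy iodides, forms C5–C6 in the presence of the free hydroxyl group without touching C1 or C7, and it turns any minor enantiomer of either partner into a separable diastereomer.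

**Step 8**
Reactants: 13 (1S)-2-{(2S)-3-(TBSO)-2-[(TBSO)methyl]-3-methylbutyl}-3-methylcyclopent-2-en-1-ol
Product: 14 (1S,2S,3S)-2-{(2S)-3-(TBSO)-2-[(TBSO)methyl]-3-methylbutyl}-3-methylcyclopentan-1-ol
Conditions: [Ir(cod)(PCy3)(py)]PF6 (cat.), H2 (1–50 bar), CH2Cl2, rt
Reagents that add atoms: none
Why: In this hydroxyl-directed homogeneous hydrogenation the cationic iridium catalyst binds the C1 hydroxyl group and adds both hydrogens to the tetrasubstituted C4=C5 alkene from that face, so syn addition makes C15 and C6 cis and the carbinol configuration fixes the absolute sense (4S,5S).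

**Step 9**
Reactants: 14 (1S,2S,3S)-2-{(2S)-3-(TBSO)-2-[(TBSO)methyl]-3-methylbutyl}-3-methylcyclopentan-1-ol
Product: 15 (2S,3S)-2-{(2S)-3-(TBSO)-2-[(TBSO)methyl]-3-methylbutyl}-3-methylcyclopentan-1-one
Conditions: Dess–Martin periodinane, NaHCO3, CH2Cl2, 0 °C
Reagents that add atoms: none
Why: Dess–Martin oxidation under bicarbonate buffer removes the now spent C1 carbinol centre under non-enolising conditions, so the cis relation at the epimerisable C5 should be kept provided the ketone is used at once.

**Step 10**
Reactants: 15 (2S,3S)-2-{(2S)-3-(TBSO)-2-[(TBSO)methyl]-3-methylbutyl}-3-methylcyclopentan-1-one; 16 isopropenylmagnesium bromide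
Product: 17 (1R,2S,3S)-2-{(2S)-3-(TBSO)-2-[(TBSO)methyl]-3-methylbutyl}-3-methyl-1-(prop-1-en-2-yl)cyclopentan-1-ol
Conditions: anhydrous CeCl3, THF; 16, −78 °C; then 15, −78 °C
Reagents that add atoms: none
Why: Organocerium 1,2-addition is chosen because the weakly basic reagent adds to enolisable ketones faster than it deprotonates them, and it attacks the carbonyl from the face opposite the two cis substituents on C4 and C5, which places the C1 oxygen cis to C6 (1R).

**Step 11**
Reactants: 17 (1R,2S,3S)-2-{(2S)-3-(TBSO)-2-[(TBSO)methyl]-3-methylbutyl}-3-methyl-1-(prop-1-en-2-yl)cyclopentan-1-ol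
Product: 18 methyl carbonate of 17 at the C1 oxygen (1R,4S,5S,7S in guaiane numbering)
Conditions: KHMDS, THF, −78 °C; ClCO2Me, −78 → 0 °C
Reagents that add atoms: methyl chloroformate, COC(=O)Cl
Why: O-acylation of the potassium alkoxide of a tertiary allylic alcohol with a chloroformate is standard, and like step 10 it is carried out before nitrogen is introduced, because a primary nitroalkane would be deprotonated by the organometallic reagent and dehydrated towards a nitrile oxide by base and chloroformate.

**Step 12**
Reactants: 18 methyl carbonate with O8-TBS and O11-TBS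
Product: 19 methyl (1R,2S,3S)-2-[(2S)-3-(TBSO)-2-(hydroxymethyl)-3-methylbutyl]-3-methyl-1-(prop-1-en-2-yl)cyclopentyl carbonate
Conditions: HF·pyridine, pyridine, THF, 0 °C
Reagents that add atoms: none
Why: Fluoride-mediated desilylation under pyridine buffer discriminates by steric access, the primary TBS ether on O8 being cleaved far faster than the tertiary one on O11, while the buffered medium spares the acid-sensitive tertiary allylic carbonate.

**Step 13**
Reactants: 19 methyl carbonate with free C8 hydroxyl group
Product: 20 methyl (1R,2S,3S)-2-[(2R)-3-(TBSO)-2-(iodomethyl)-3-methylbutyl]-3-methyl-1-(prop-1-en-2-yl)cyclopentyl carbonate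
Conditions: I2, PPh3, imidazole, CH2Cl2, 0 °C → rt
Reagents that add atoms: iodine, II
Why: Appel-type iodination of the primary alcohol runs under near-neutral conditions that the carbonate, the alkene and the tertiary silyl ether tolerate, and the change of the C7 descriptor is only a change of substituent priority.

**Step 14**
Reactants: 20 methyl carbonate with C8 iodide
Product: 21 methyl (1R,2S,3S)-2-[(2S)-3-(TBSO)-3-methyl-2-(nitromethyl)butyl]-3-methyl-1-(prop-1-en-2-yl)cyclopentyl carbonate (cyclisation precursor)
Conditions: NaNO2, phloroglucinol, DMSO, rt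
Reagents that add atoms: sodium nitrite, [Na+].[O-]N=O
Why: Kornblum displacement of a primary iodide by nitrite in a dipolar aprotic solvent gives the nitroalkane by attack through nitrogen, phloroglucinol intercepts the nitrite ester from attack through oxygen before it can nitrosate the product, and that ester can be methanolysed back to 19.

**Step 15**
Reactants: 21 methyl (1R,2S,3S)-2-[(2S)-3-(TBSO)-3-methyl-2-(nitromethyl)butyl]-3-methyl-1-(prop-1-en-2-yl)cyclopentyl carbonate
Product: 22 (4S,5S,7S,8S)-11-(TBSO)-8-nitroguai-1(10)-ene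
Conditions: Pd(PPh3)4 (10 mol %), THF, 5 mM by slow addition of 21, 50 °C
Reagents that add atoms: none
Why: Zerovalent palladium binds the C9=C10 methylene and expels the C1 carbonate from the face anti to the metal, CO2 is lost, and the methoxide set free deprotonates the far more acidic C8H2NO2 group, so that a cationic 2-methylallyl complex of divalent palladium spanning C1–C10–C9 and its own nitronate arise together without added base; carbon C8 then attacks C9 anti to palladium, forming C8–C9 and the C1=C10 alkene and returning the catalyst. The closest known reaction type is the intramolecular Tsuji–Trost allylic alkylation of nitroalkanes with allylic carbonates under neutral conditions. The seven-membered ring closes in the endo mode, all three allyl carbons becoming ring members, which is geometrically possible because C1 is fully substituted and C5 can take the anti position of the allyl unit (C9 cis to C5); the rotamer with C2 anti cannot close and has to drain into the productive one by η3–η1–η3 interconversion. The carbonate of 21 lies on the same face as the C6 tether, so ionisation puts the metal on the opposite face and leaves the nitronate correctly placed, and exchange of the metal between the faces through the η1 form at the CH2 terminus makes the C1 configuration uncritical. The only new stereocentre, C8, keeps an acidic hydrogen and should settle under methoxide equilibration with the nitro group trans to the bulky C7 substituent, and it is erased in step 16 in any case. The selectivity needed is attack at C9 rather than at C1 (5-exo closure to a diquinane) or proton loss to a diene, and it rests on the preference of triphenylphosphine-ligated allylpalladium for attack of stabilised carbanions at the unsubstituted terminus, reinforced here because bonding at C1 would join a quaternary carbon to a nitronate carbon already flanked by the CMe2OTBS-bearing C7, while high dilution suppresses intermolecular alkylation.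

**Step 16**
Reactants: 22 (4S,5S,7S,8S)-11-(TBSO)-8-nitroguai-1(10)-ene
Product: 24 (4S,5S,7R)-11-(TBSO)guai-1(10)-en-8-one, via sodium nitronate 23 (not isolated)
Conditions: NaOMe, MeOH, 0 °C; then aq. TiCl3, NH4OAc, THF/H2O, 0 °C → rt
Reagents that add atoms: water, O
Why: The reductive Nef reaction (nitronate, then buffered aqueous TiCl3) leads through oxime and imine to the ketone near neutral pH, which should spare the silyl ether, keep the C1=C10 alkene out of conjugation and leave unchanged the α-centre C7, whose bulky substituent already sits in the favoured pseudo-equatorial position cis-1,3 to the C4–C5 bond.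

**Step 17**
Reactants: 24 (4S,5S,7R)-11-(TBSO)guai-1(10)-en-8-one
Product: 25 (4S,5S,7R)-11-hydroxyguai-1(10)-en-8-one
Conditions: aq. HF, MeCN, 0 °C → rt
Reagents that add atoms: none
Why: Acidic fluoride desilylation frees the tertiary C11 hydroxyl group without the basic conditions that would invite retro-aldol loss of acetone or β-elimination from the β-hydroxy ketone.

**Step 18**
Reactants: 25 (4S,5S,7R)-11-hydroxyguai-1(10)-en-8-one
Product: 26 (4S,5S,7S,8S)-guai-1(10)-ene-8,11-diol
Conditions: Me4NBH(OAc)3, AcOH/MeCN, −30 °C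
Reagents that add atoms: none
Why: In this hydroxyl-directed triacetoxyborohydride reduction of the Evans–Saksena type, ligand exchange binds boron to O11 and hydride is delivered intramolecularly to the C8 carbonyl from the face that carries C11, so H8 ends cis and O8 trans to the C7 substituent (8S).

**Step 19**
Reactants: 27 (E)-4-hydroxycinnamic acid (p-coumaric acid)
Product: 29 (E)-4-(TBSO)cinnamic acid, via silyl ester 28 (not isolated)
Conditions: TBSCl, imidazole, DMF, rt; then AcOH/THF/H2O, rt
Reagents that add atoms: tert-butyldimethylsilyl chloride, CC(C)(C)[Si](C)(C)Cl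
Why: Exhaustive silylation followed by selective hydrolysis of the much more labile silyl ester gives the phenol-protected acid with the (E)-alkene untouched.

**Step 20**
Reactants: 26 (4S,5S,7S,8S)-guai-1(10)-ene-8,11-diol; 29 (E)-4-(TBSO)cinnamic acid
Product: 30 (4S,5S,7S,8S)-11-hydroxyguai-1(10)-en-8-yl (E)-4-(TBSO)cinnamate
Conditions: EDC·HCl, DMAP, CH2Cl2, rt
Reagents that add atoms: none
Why: Steglich esterification acylates the secondary O8 hydroxyl group with retention at C8, the tertiary C11 hydroxyl group being too hindered to compete.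

**Step 21**
Reactants: 30 (4S,5S,7S,8S)-11-hydroxyguai-1(10)-en-8-yl (E)-4-(TBSO)cinnamate
Product: 31 (4S,5S,7S,8S)-11-hydroxyguai-1(10)-en-8-yl (E)-4-hydroxycinnamate (target CNP0403230.1)
Conditions: TBAF, AcOH, THF, 0 °C
Reagents that add atoms: none
Why: Fluoride cleavage of an aryl silyl ether is fast at 0 °C, and buffering with acetic acid keeps phenoxide and fluoride from attacking the cinnamate ester.

**Compound list**

1 | 3-methylbut-2-en-1-ol (prenol) | CC(C)=CCO | starting material
2 | (R)-(3,3-dimethyloxiran-2-yl)methanol | OC[C@H]1OC1(C)C | intermediate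
3 | vinylmagnesium bromide | C=C[Mg]Br | starting material
4 | (S)-2-ethenyl-3-methylbutane-1,3-diol | C=C[C@@H](CO)C(C)(C)O | intermediate
5 | (S)-1,3-bis(TBSO)-2-ethenyl-3-methylbutane | C=C[C@@H](CO[Si](C)(C)C(C)(C)C)C(C)(C)O[Si](C)(C)C(C)(C)C | intermediate
6 | (S)-3-(TBSO)-2-[(TBSO)methyl]-3-methylbutanal | O=C[C@@H](CO[Si](C)(C)C(C)(C)C)C(C)(C)O[Si](C)(C)C(C)(C)C | intermediate
7 | (S)-3-(TBSO)-2-[(TBSO)methyl]-3-methylbutan-1-ol | OC[C@@H](CO[Si](C)(C)C(C)(C)C)C(C)(C)O[Si](C)(C)C(C)(C)C | intermediate
8 | (S)-1,3-bis(TBSO)-2-(iodomethyl)-3-methylbutane | IC[C@@H](CO[Si](C)(C)C(C)(C)C)C(C)(C)O[Si](C)(C)C(C)(C)C | intermediate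
9 | 2-bromo-3-methylcyclopent-2-en-1-one | CC1=C(Br)C(=O)CC1 | starting material
10 | (S)-2-bromo-3-methylcyclopent-2-en-1-ol | CC1=C(Br)[C@@H](O)CC1 | intermediate
11 | alkyllithium from 8 (lithium on C6) | [Li]C[C@@H](CO[Si](C)(C)C(C)(C)C)C(C)(C)O[Si](C)(C)C(C)(C)C | intermediate
12 | lithium B-alkyl-B-methoxy-9-BBN borate (boron on C6) | [Li+].CO[B-]1(C[C@@H](CO[Si](C)(C)C(C)(C)C)C(C)(C)O[Si](C)(C)C(C)(C)C)C2CCCC1CCC2 | intermediate
13 | (1S)-2-{(2S)-3-(TBSO)-2-[(TBSO)methyl]-3-methylbutyl}-3-methylcyclopent-2-en-1-ol | CC1=C(C[C@@H](CO[Si](C)(C)C(C)(C)C)C(C)(C)O[Si](C)(C)C(C)(C)C)[C@@H](O)CC1 | intermediate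
14 | (1S,2S,3S)-2-{(2S)-3-(TBSO)-2-[(TBSO)methyl]-3-methylbutyl}-3-methylcyclopentan-1-ol | O[C@H]1CC[C@H](C)[C@@H]1C[C@@H](CO[Si](C)(C)C(C)(C)C)C(C)(C)O[Si](C)(C)C(C)(C)C | intermediate
15 | (2S,3S)-2-{(2S)-3-(TBSO)-2-[(TBSO)methyl]-3-methylbutyl}-3-methylcyclopentan-1-one (cis) | O=C1CC[C@H](C)[C@@H]1C[C@@H](CO[Si](C)(C)C(C)(C)C)C(C)(C)O[Si](C)(C)C(C)(C)C | intermediate
16 | isopropenylmagnesium bromide | CC(=C)[Mg]Br | starting material
17 | (1R,2S,3S)-2-{(2S)-3-(TBSO)-2-[(TBSO)methyl]-3-methylbutyl}-3-methyl-1-(prop-1-en-2-yl)cyclopentan-1-ol | CC(=C)[C@@]1(O)CC[C@H](C)[C@@H]1C[C@@H](CO[Si](C)(C)C(C)(C)C)C(C)(C)O[Si](C)(C)C(C)(C)C | intermediate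
18 | methyl carbonate of 17 | CC(=C)[C@@]1(OC(=O)OC)CC[C@H](C)[C@@H]1C[C@@H](CO[Si](C)(C)C(C)(C)C)C(C)(C)O[Si](C)(C)C(C)(C)C | intermediate
19 | methyl carbonate with free C8 hydroxyl group (7S) | CC(=C)[C@@]1(OC(=O)OC)CC[C@H](C)[C@@H]1C[C@@H](CO)C(C)(C)O[Si](C)(C)C(C)(C)C | intermediate
20 | methyl carbonate with C8 iodide (7R) | CC(=C)[C@@]1(OC(=O)OC)CC[C@H](C)[C@@H]1C[C@@H](CI)C(C)(C)O[Si](C)(C)C(C)(C)C | intermediate
21 | methyl carbonate with C8 nitro group (7S), cyclisation precursor | CC(=C)[C@@]1(OC(=O)OC)CC[C@H](C)[C@@H]1C[C@@H](C[N+](=O)[O-])C(C)(C)O[Si](C)(C)C(C)(C)C | intermediate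
22 | (4S,5S,7S,8S)-11-(TBSO)-8-nitroguai-1(10)-ene | CC1=C2CC[C@H](C)[C@@H]2C[C@H](C(C)(C)O[Si](C)(C)C(C)(C)C)[C@@H]([N+](=O)[O-])C1 | intermediate
23 | sodium nitronate of 22 | CC1=C2CC[C@H](C)[C@@H]2C[C@H](C(C)(C)O[Si](C)(C)C(C)(C)C)C(=[N+]([O-])[O-])C1.[Na+] | intermediate
24 | (4S,5S,7R)-11-(TBSO)guai-1(10)-en-8-one | CC1=C2CC[C@H](C)[C@@H]2C[C@H](C(C)(C)O[Si](C)(C)C(C)(C)C)C(=O)C1 | intermediate
25 | (4S,5S,7R)-11-hydroxyguai-1(10)-en-8-one | CC1=C2CC[C@H](C)[C@@H]2C[C@H](C(C)(C)O)C(=O)C1 | intermediate
26 | (4S,5S,7S,8S)-guai-1(10)-ene-8,11-diol | CC1=C2CC[C@H](C)[C@@H]2C[C@H](C(C)(C)O)[C@@H](O)C1 | intermediate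
27 | (E)-4-hydroxycinnamic acid | OC(=O)/C=C/c1ccc(O)cc1 | starting material
28 | TBS (E)-4-(TBSO)cinnamate | CC(C)(C)[Si](C)(C)OC(=O)/C=C/c1ccc(O[Si](C)(C)C(C)(C)C)cc1 | intermediate
29 | (E)-4-(TBSO)cinnamic acid | OC(=O)/C=C/c1ccc(O[Si](C)(C)C(C)(C)C)cc1 | intermediate
30 | (4S,5S,7S,8S)-11-hydroxyguai-1(10)-en-8-yl (E)-4-(TBSO)cinnamate | CC1=C2CC[C@H](C)[C@@H]2C[C@H](C(C)(C)O)[C@@H](OC(=O)/C=C/c2ccc(O[Si](C)(C)C(C)(C)C)cc2)C1 | intermediate
31 | (4S,5S,7S,8S)-11-hydroxyguai-1(10)-en-8-yl (E)-4-hydroxycinnamate | CC1=C2CC[C@H](C)[C@@H]2C[C@H](C(C)(C)O)[C@@H](OC(=O)/C=C/c2ccc(O)cc2)C1 | target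

**Step count**

- Total step count: 21.
- Longest linear sequence: 19 steps, from 1 through steps 1–5, 7–18, 20 and 21.

**Steps most likely to fail**

**Step 15.** The nitronate may bond to the proximal allyl terminus C1, because five-membered closure is kinetically quicker than the seven-membered endo closure. The fallback accepts that closure and expands the ring afterwards.
- It sets out from 21 and returns at 24.
- The same palladium conditions would give the cis-fused 1-isopropenyl-8-nitrobicyclo[3.3.0]octane F1.
- The buffered TiCl3 Nef conditions of step 16 would convert F1 into the α-isopropenyl ketone F2, a β,γ-unsaturated ketone with its acyl carbon C8 on the quaternary C1.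
- Direct irradiation of F2 (about 300 nm, cyclohexane) triggers the known photochemical 1,3-acyl shift. The C8–C1 bond breaks and C8 rebonds at C9, which enlarges the ring by two carbons and creates the C1=C10 alkene of 24 with C5 and C7 untouched.

**Step 8.** Hydrogen uptake at the hindered tetrasubstituted alkene may be too slow, so that redox isomerisation of the allylic alcohol or loss of a silyl group at the acidic iridium hydride takes over. The fallback gives up direction by the hydroxyl group.
- It sets out from 13 and returns at 15.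
- Oxidation with MnO2 gives the enone F3.
- Heterogeneous hydrogenation of F3 over Pd/C in ethyl acetate still adds hydrogen syn and so still gives only cis-2,3-disubstituted ketones, but on both faces.
- Because C7 is fixed, 15 and the (4R,5R) isomer F4 are diastereomers, and F4 is removed by chromatography on neutral silica.

**Step 16.** Hydrolysis of the hindered nitronate may stall at the oxime stage, or the alkene may slip into conjugation, or silanolate may be eliminated while the mixture is pushed. The fallback replaces the Nef reaction by reduction and transamination.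
- It sets out from 22 and returns at 24.
- NiCl2·6H2O/NaBH4 in methanol reduces the nitro group to the primary amine F5 without touching the tetrasubstituted alkene.
- Condensation of F5 with 3,5-di-tert-butyl-1,2-benzoquinone followed by prototropic shift gives the N-(2-hydroxyaryl) ketimine F6.
- Aqueous oxalic acid hydrolyses F6 to 24.

**Further compounds**

F1 | step 15 | cis-fused bicyclo[3.3.0]octane from C8–C1 bonding: 1-isopropenyl, 4-methyl, 7-(2-TBSO-propan-2-yl), 8-nitro (guaiane numbering, C8 epimers) | CC(=C)[C@@]12CC[C@H](C)[C@@H]1C[C@H](C(C)(C)O[Si](C)(C)C(C)(C)C)C2[N+](=O)[O-]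
F2 | step 15 | corresponding bicyclo[3.3.0]octan-8-one with the isopropenyl group on the α-quaternary C1 | CC(=C)[C@@]12CC[C@H](C)[C@@H]1C[C@H](C(C)(C)O[Si](C)(C)C(C)(C)C)C2=O
F3 | step 8 | 2-{(2S)-3-(TBSO)-2-[(TBSO)methyl]-3-methylbutyl}-3-methylcyclopent-2-en-1-one | CC1=C(C[C@@H](CO[Si](C)(C)C(C)(C)C)C(C)(C)O[Si](C)(C)C(C)(C)C)C(=O)CC1
F4 | step 8 | (2R,3R)-2-{(2S)-3-(TBSO)-2-[(TBSO)methyl]-3-methylbutyl}-3-methylcyclopentan-1-one | O=C1CC[C@@H](C)[C@H]1C[C@@H](CO[Si](C)(C)C(C)(C)C)C(C)(C)O[Si](C)(C)C(C)(C)C
F5 | step 16 | (4S,5S,7S,8S)-8-amino-11-(TBSO)guai-1(10)-ene | CC1=C2CC[C@H](C)[C@@H]2C[C@H](C(C)(C)O[Si](C)(C)C(C)(C)C)[C@@H](N)C1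
F6 | step 16 | N-(3,5-di-tert-butyl-2-hydroxyphenyl) ketimine of 24 | CC1=C2CC[C@H](C)[C@@H]2C[C@H](C(C)(C)O[Si](C)(C)C(C)(C)C)C(=Nc2cc(C(C)(C)C)cc(C(C)(C)C)c2O)C1
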